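The earlier runs and the new flask are calculated for an exercise.

The easy step first: average the last two readings of Tuesday's run, and you have most of the quick number you asked for.

| setting | Tuesday's | Thursday's | oak | birch | alder |
|---|---|---|---|---|---|
| starting material | 0.059 M | 0.13 M | 0.088 M | 0.088 M | 0.088 M |
| reagent | 0.132 M | 0.132 M | 0.132 M | 0.132 M | 0.132 M |
| protic impurity | 1.76 mM | 1.76 mM | 1.76 mM | 1.76 mM | 1.76 mM |
| temperature | 85 °C | 100 °C |  | 90 °C | 110 °C |
| remark | run made earlier | run made earlier | at 90 °C until 80 min, from then on at 110 °C |  |  |
| time |  |  | 4.0 h | 4.0 h | 4.0 h |

| run | time / h | target / % |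
|---|---|---|
| Tuesday's | 0.833 | 17.1 |
| Tuesday's | 1.50 | 18.3 |
| Tuesday's | 2.50 | 20.5 |
| Tuesday's | 3.00 | 22.1 |
| Tuesday's | 4.00 | 20.7 |
| Thursday's | 0.200 | 8.7 |
| Thursday's | 0.417 | 12.4 |
| Thursday's | 0.667 | 14.5 |
| Thursday's | 1.33 | 16.4 |
| Thursday's | 2.50 | 18.2 |

(standard deviation of a reading: 1 percentage point)

1. which flask leads in amount of target, in percent of the starting material charged ("all alike" within 1.5 percentage points) (oak / birch / alder / all alike)
2. how much target is there at the end, in percent of the starting material charged: oak
3. how much target is there at the end, in percent of the starting material charged: birch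
4. how much target is there at the end, in percent of the starting material charged: alder

- a reading or a percentage of target counts all its forms, free or not

    target share = (22.1 % + 20.7 %) / 2 = 21.4 %

Call this the target share: the part of the charge I expect to end as target, so long as reagent is not short. Tuesday's flask held 2.24 equivalents of reagent. Assuming that each starting material reacting takes at most one reagent, my working rule is:

    target at the end ≈ target share × the smaller of one and (reagent / starting material)

In oak, birch and alder that ratio is 1.50, above one, so starting material is the limiting reagent and the rule gives 21.4 % for each.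

Temperature, the setting that separates your flasks, enters as a correction to that figure, and I can't size it. Tuesday's two readings differ from each other by 1.4 percentage points, which is less than the margin of 1.5 points. Thursday's last reading, 18.2 % at 2.50 h, is lower, but that run differs from Tuesday's in temperature, in starting material and in the time of the reading, so I can't put the gap on one of them. The rule gives one figure for oak, birch and alder, so my answer is all alike.

Your forecast says the same, all alike, with oak at 20.2 % (17.5 % to 23 %), birch at 21 % (18.8 % to 23.3 %) and alder at 20.4 % (17.5 % to 23.5 %). Its ground: “The burst percentage barely depends on concentration or temperature”. My figure stands 1 point above its alder.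

The flasks give all alike: oak 22.8 %, birch 22.1 %, alder 22.4 %, a spread of 0.70 points.

    2 starting material → self-condensation product (k = 4.20 × 10⁻⁴ L mol⁻¹ s⁻¹, Ea = 83.0 kJ mol⁻¹)
    starting material + protic impurity → quenched substrate (k = 0.0240 L mol⁻¹ s⁻¹, Ea = 77.0 kJ mol⁻¹)
    starting material + reagent → isomer of the product (k = 0.00290 L mol⁻¹ s⁻¹, Ea = 70.0 kJ mol⁻¹)
    starting material + reagent → target (k = 9.80 × 10⁻⁴ L mol⁻¹ s⁻¹, Ea = 70.0 kJ mol⁻¹)
    starting material + target ⇌ idle adduct, settled at all times (K = 9.70 L mol⁻¹, ΔH = 5.00 kJ mol⁻¹)
    (constants at 90 °C)

Birch still holds 2.26 % of the starting material charged, unbound, at 4.00 h, and at the target share that remainder counts for 0.484 % of the charge as target. Now take a neighbour of alder charged with 0.22 M of starting material, where reagent is short at 0.600 equiv. The rule gives it 12.8 %. That flask ends with 15.1 % of target and 0.65 % of its reagent left.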